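## Analysis of the target

Integric acid (37) is an eremophilane. Ring A (C1–C5, C10) carries the acyloxy group on C1 and the carboxyl C15 on C4. Ring B (C5–C10) carries the 2-substituted acrolein C11–C13 on C7, the C8 ketone and the C9=C10 alkene. C14 is the methyl group on the quaternary ring-fusion carbon C5.

The bicycle has four stereocentres. O1, C15 and C14 lie on one face of ring A; the C7 side chain lies on the other face, trans to C14 and equatorial on ring B. The fifth stereocentre, C4′ of the (2E,4S)-2,4-dimethyloct-2-enoyl ester, has no stereochemical contact with the core and must come from a separate enantiopure fragment.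

The molecule is sensitive. C7–H is α to the ketone and γ to the enal, so base can epimerise C7 or move the C11=C12 alkene into conjugation. The α-methylene aldehyde is a strong Michael acceptor. The C1 ester is allylic, and the C15 acid has to be freed in its presence, which rules out a final saponification.

The hard part is the C4–C5 junction (a carboxyl-bearing methine next to a quaternary carbon) together with the 1,4-cis relationship between C15 on C4 and the oxygen on C1. That 1,4-cis pair is the carbonyl carbon and the ring oxygen of a 2-pyrone after it has added across an alkene: an O1–C15 lactone bridge over ring A, with C5 and C10 as the two carbons of the dienophile.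

## Retrosynthetic reasoning

**C15 acid (37 ⇒ 36).** The last operation only unmasks the acid. C15 is carried as a 4-methoxybenzyl ester because 37 tolerates brief dilute acid but not the base a simple alkyl ester would need.

**C11=C12 (36 ⇒ 35).** The exocyclic methylene carbon C12 is cut from C11, leaving an acetaldehyde side chain on C7. The forward reaction is an aldehyde α-methylenation, selective for the aldehyde over the C8 ketone. It creates the reactive acrolein one step before the end.

**C1–O acyl bond (35 ⇒ 23 + 33).** Cutting the ester separates the core alcohol 23 from the side-chain acid 33, so the remote C4′ centre is made independently. Acid 33 goes back through ester 32 to a Wittig reaction of ylide 30 with aldehyde 31 (C2′=C3′). Aldehyde 31 comes from alcohol 29, and 29 from the auxiliary-controlled methylation product 28 of imide 26, assembled from 24 and 25.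

**C13 (23 ⇒ 22 ⇒ 21).** The aldehyde carbon is the inner carbon of a terminal alkene, so the side chain on C7 is an allyl group in 21. The alkene is cleaved before the side-chain enoate is attached, so no competing alkene is present; the silyl ether on O1 is removed afterwards.

**C7–C11 and C6–H (21 ⇒ 19).** Both bonds are cut together, giving the cross-conjugated dienone 19. In the forward direction, hydride adds to C6 and forms the C7 enolate regiospecifically, and this enolate is allylated. The axial C14 methyl group directs the electrophile to the opposite face, which is also the equilibrium configuration at C7.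

**C9=C10 and protecting groups (19 ⇒ 17 ⇒ 16 ⇒ 14 ⇒ 12).** Removing the C9=C10 alkene leads to enone 17, whose only enolisable position is C9. 17 is the silyl ether of 16, and 16 the ester of acid 12. The cycloaddition below has no control over the diene face: the strongly Lewis-acidic chiral catalysts that could control the enal would ionise the ketal and are untested with a pyrone diene. The material is therefore resolved at 12, through salt 14 with amine 13. Acid 12 is the first intermediate with a free carboxyl group and no aldehyde.

**C6–C7 and the O1–C15 bridge (12 ⇒ 9).** The enone is cut by a retro-aldol condensation between the methyl ketone carbon C7 and the C6 aldehyde, and the hydroxy acid is re-closed to the lactone. In 9 the two carbonyl arms are trans on a rigid bicycle and cannot reach each other, so ring B can only close once the lactone is cut. One basic operation therefore does both: hydrolysis frees ring A to a chair, then the aldol condensation closes ring B. The trans ring fusion this gives is harmless because C10 later becomes sp2.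

**Functional-group changes (9 ⇒ 8 ⇒ 7 ⇒ 6).** These restore the ketal, the C2=C3 alkene and the bromine on C4.

**Key disconnection (6 ⇒ 4 + 5).** C4–C5 and C1–C10 are cut. Pyrone 5 supplies C1–C4, C15 and O1; enal 4 supplies C5, C10, C14 and the masked ring B carbons. The forward Diels–Alder reaction sets C1, C4, C5 and C10 in one step. The bromine makes the pyrone reactive enough and is removed later at a bridgehead whose configuration is locked.

**Precursor (4 ⇒ 2 + 3; 2 ⇒ 1).** The C5=C10 alkene is cut by a Wittig disconnection to aldehyde 2 and ylide 3. Aldehyde 2 comes from the commercial ketal ester 1 by partial reduction.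

## Alternatives that were turned down

**Alternative 1:** C5–C6 by an anionic oxy-Cope rearrangement.
- **Forward step:** a tertiary potassium alkoxide at C8 carries the C6=C7 vinyl group and sits on a bicyclo[2.2.2]octene made of the ring A carbons and a temporary C3–C8 bond. It rearranges through a boat-like six-centre transition state: C5–C6 forms, C3–C8 breaks, and the cis-fused keto enoate A1 arises as its C7–C8 enolate.
- **For:** the shift is strongly driven by enolate formation and makes quaternary C5 and ring B at once. It delivers the C8 ketone with a regiodefined C7 enolate, so the C7 side chain could be attached directly. On this point it is stronger than the chosen route, which needs aldol closure, dehydrogenation and reduction to reach the same enolate.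
- **Against:** the accepting terminus C5 is the methyl-bearing end of a tetrasubstituted, ester-conjugated alkene, which retards the [3,3] shift. A1 leaves C4 as an sp2 carbon, so the C15/C14 relationship depends on a later face-selective reduction of a hindered enoate on a flexible cis-decalin. The C1 benzyloxy centre has to be built into the bicyclic precursor, which itself needs a cycloaddition and a face-selective vinyl addition. The benzyl ether must later be removed beside alkenes.
- **Comparison:** the step count to the precursor is similar and absolute configuration is equally unsolved. The chosen cycloaddition instead fixes O1, C15 and C14 together and brings C1 and C15 at their final oxidation levels.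

**Alternative 2:** C4–C5 by an Ireland–Claisen ring contraction.
- **Forward step:** an eight-membered lactone joins C15 to an allylic oxygen on C9 of a ring B cyclohexene. Its silyl ketene acetal rearranges: C4–C5 forms, C9–O breaks, ring A closes and the alkene moves to C9=C10, giving acid A2.
- **For:** the C9=C10 alkene and a protected C8 ketone appear without a dehydrogenation, and chirality is transferred from the C9 carbinol, so absolute configuration could come from an enantioenriched allylic alcohol. On both points it is stronger than the chosen route.
- **Against:** the transition state enforced by the medium ring gives A2 with C4 epimeric to the target. An esterification, epimerisation and hydrolysis sequence next to the quaternary carbon would be needed, and its equilibrium position is not assured. The eight-membered lactone needs a medium-ring lactonisation of a precursor that already holds the C1 and C9 stereocentres.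
- **Comparison:** more steps before the key step and a stereochemical correction after it. The chosen route gets C4 right by construction, because C15 is tied to O1 when the bond to C5 forms.

**Alternative 3:** C1–C10 by an intramolecular Stetter reaction.
- **Forward step:** a chiral triazolylidene carbene converts the C1 aldehyde of a side chain on a 4-methylcyclohexa-2,5-dienone into an acyl anion equivalent. It adds to C10 of one of the two enantiotopic enone arms and gives the cis-fused diketone A3.
- **For:** the precursor is achiral and short to make, and C5 and C10 are set catalytically with absolute control. This is clearly stronger than the chosen route, whose cycloaddition is racemic and must be resolved.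
- **Against:** A3 holds neither the C1 nor the C4 stereocentre. The C1 ketone must be reduced to the alcohol cis to C14. The C4 methylene must be converted, by face-selective hydroboration and two oxidations, into a carboxyl group cis to C14. Both rely on substrate control on a cis-decalin. Closing a six-membered carbocycle through an all-carbon tether is also less favourable for this reaction than the five-membered, heteroatom-tethered cases.
- **Comparison:** fewer steps to the bicycle and better absolute control, but three oxidation-level changes and two uncontrolled stereocentres on ring A. The chosen route offers the O1/C15/C14 relationship in one step at the correct oxidation levels.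

Key step: step 3

## Route

Remarks on the chemistry:
- Compounds 6 to 12 are racemates; their names and SMILES show the enantiomer that is carried on from step 8.
- The less soluble salt in step 8 must contain the acid enantiomer drawn; which enantiomer of 1-phenylethylamine achieves this is to be established on the first run.
- Atom numbers are eremophilane numbers (C1–C15) unless a bicycle name is given.

Step 1
Reactants: 1 ethyl 2-(2-methyl-1,3-dioxolan-2-yl)acetate (the commercial ethylene ketal of ethyl acetoacetate)
Product: 2 2-(2-methyl-1,3-dioxolan-2-yl)acetaldehyde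
Conditions: i-Bu2AlH (1.05 equiv), CH2Cl2, −78 °C; MeOH, aq. KNaC4H4O6
Reagents that add atoms: none
Why: Partial reduction of an ester; at −78 °C the aluminium hemiacetal is held by chelation to a ketal oxygen and collapses to the aldehyde only on work-up. No stereocentre is involved.

Step 2
Reactants: 2 2-(2-methyl-1,3-dioxolan-2-yl)acetaldehyde; 3 2-(triphenylphosphoranylidene)propanal
Product: 4 (E)-2-methyl-4-(2-methyl-1,3-dioxolan-2-yl)but-2-enal
Conditions: toluene, 80 °C
Reagents that add atoms: none
Why: Wittig olefination with a formyl-stabilised ylide, which gives the E trisubstituted enal; the conjugated, α-branched product is much less electrophilic than 2, so a second olefination is slow. The ylide is too weakly basic to eliminate the β-ketal oxygen of 2.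

Step 3
Reactants: 4 (E)-2-methyl-4-(2-methyl-1,3-dioxolan-2-yl)but-2-enal; 5 3-bromo-2H-pyran-2-one
Product: 6 racemic lactone-bridged bromo aldehyde, 4-bromo-5-methyl-6-[(2-methyl-1,3-dioxolan-2-yl)methyl]-3-oxo-2-oxabicyclo[2.2.2]oct-7-ene-5-carbaldehyde (bicycle numbering: formyl group syn to the C7=C8 bridge, methyl group and side chain syn to the lactone bridge)
Conditions: 5 (1.5 equiv), CH2Cl2 (2 M), BHT (cat.), 12 kbar, 40 °C, 72 h
Reagents that add atoms: none
Why: A concerted, asynchronous, normal-demand [4+2] cycloaddition with the pyrone as diene and C5=C10 of 4 as dienophile; the closest known reaction type is the thermal Diels–Alder addition of 3-bromo-2-pyrone to acrolein and acrylates, which gives isolable bromo lactones. Ring A closes by the cycloaddition itself (two σ bonds, suprafacial on both partners) as a boat spanned by the O–C(=O) bridge that the pyrone brings with it. The regiochemistry needed is C10 to pyrone C6 and the formyl-bearing C5 to the brominated C3; this is the orientation 3-bromo-2-pyrone shows with acceptor alkenes, because the β-carbon of the enal pairs with the diene terminus next to the ring oxygen. C1 and C4 are bridgeheads of one lactone and are therefore cis. C5 is set by the endo position of the formyl group: it gains secondary overlap with the diene, and the two alkyl groups of the enal prefer the open side next to the lactone oxygens, where no hydrogen projects; this turns C14 towards the lactone. C10 follows from the E geometry of 4, which is transferred stereospecifically. High pressure is used because the activation volume is strongly negative, so a trisubstituted enal should react at 40 °C, well below the temperature at which the adduct loses CO2. Nothing controls the face of the diene, so 6 is racemic; absolute configuration is introduced in step 8.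

Step 4
Reactants: 6 racemic lactone-bridged bromo aldehyde
Product: 7 racemic 5-methyl-6-[(2-methyl-1,3-dioxolan-2-yl)methyl]-3-oxo-2-oxabicyclo[2.2.2]oct-7-ene-5-carbaldehyde
Conditions: Bu3SnH (1.5 equiv, 0.5 M), AIBN (cat.), benzene, 80 °C; aq. KF
Reagents that add atoms: none
Why: Radical chain dehalogenation of a tertiary α-bromo lactone; the bridgehead radical is a localised σ radical that abstracts hydrogen from the concentrated stannane faster than it can add to the neighbouring formyl group. C4 is a bridgehead, so its configuration cannot change.

Step 5
Reactants: 7 racemic debrominated alkene lactone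
Product: 8 racemic 5-methyl-6-[(2-methyl-1,3-dioxolan-2-yl)methyl]-3-oxo-2-oxabicyclo[2.2.2]octane-5-carbaldehyde
Conditions: H2 (1 atm), 5% Rh/Al2O3, EtOAc, rt
Reagents that add atoms: none
Why: Heterogeneous hydrogenation of the strained disubstituted bridge alkene, the most accessible π bond; rhodium is chosen over palladium because the C1–O bond is allylic until the alkene is saturated and could be hydrogenolysed. After this step CO2 can no longer be lost by cycloreversion.

Step 6
Reactants: 8 racemic saturated ketal lactone
Product: 9 racemic 5-methyl-3-oxo-6-(2-oxopropyl)-2-oxabicyclo[2.2.2]octane-5-carbaldehyde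
Conditions: 1 M HCl, THF, rt
Reagents that add atoms: water, O
Why: Acid-catalysed ketal hydrolysis, which the lactone tolerates. The lactone is kept on purpose: C6 on C5 and C9 on C10 are trans on the rigid bicycle (dihedral angle near 120°), so the keto aldehyde cannot undergo aldol closure and is isolated as such.

Step 7
Reactants: 9 racemic keto aldehyde lactone
Product: 12 racemic 4-hydroxy-8a-methyl-6-oxo-1,2,3,4,4a,5,6,8a-octahydronaphthalene-1-carboxylic acid (trans-fused; C1–OH axial and cis to C14 and C15; C6=C7 enone), via ring-opened keto aldehyde acid 10 (not isolated), via aldol 11 (not isolated)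
Conditions: KOH (4 equiv), THF/H2O, rt to 50 °C; then 1 M HCl, 0 °C
Reagents that add atoms: potassium hydroxide, [K+].[OH-]
Why: Hydroxide cuts the strained lactone; ring A relaxes to the chair with C6 and C9 equatorial, and the methyl ketone enolate (C7) adds to the non-enolisable C6 aldehyde (6-enolendo-exo-trig aldol, the only mode that gives a six-membered ring), followed by E1cB loss of water. The new ring is trans-fused because C6 and C9 were trans in 9. C4 cannot epimerise as a carboxylate, and the hydroxy acid of the trans-decalin cannot relactonise without forcing ring A back into a boat.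

Step 8
Reactants: 12 racemic hydroxy enone acid; 13 1-phenylethylamine (the enantiomer that crystallises with the acid drawn)
Product: 14 1-phenylethylammonium salt of the enantiomer of 12 that has the configuration of 37 at C1, C4 and C5
Conditions: 13 (1.0 equiv), EtOAc/acetone, 50 to 4 °C; recrystallisation
Reagents that add atoms: none
Why: Classical resolution through diastereomeric ammonium carboxylate salts, which differ in lattice energy and solubility; the rigid trans-decalin with a hydroxyl group near the carboxylate favours well-ordered salts. No stereocentre is formed; the four centres set in step 3 are sorted by absolute configuration.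

Step 9
Reactants: 14 1-phenylethylammonium salt
Product: 16 4-methoxybenzyl 4-hydroxy-8a-methyl-6-oxo-1,2,3,4,4a,5,6,8a-octahydronaphthalene-1-carboxylate (single enantiomer), via free acid 15 (not isolated)
Conditions: EtOAc/1 M HCl, 0 °C; then 4-MeOC6H4CH2Cl (1.2 equiv), KHCO3, Bu4NI (cat.), DMF, rt
Reagents that add atoms: 4-methoxybenzyl chloride, COc1ccc(CCl)cc1
Why: The acid wash frees the enantiopure acid, whose carboxylate is O-alkylated by the benzylic chloride (SN2). The carbonyl group is never activated, so neither relactonisation nor C4 epimerisation can occur, and hydrogencarbonate does not alkylate the hindered alcohol. The 4-methoxybenzyl ester is chosen because acid, not base, removes it at the end.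

Step 10
Reactants: 16 4-methoxybenzyl hydroxy enone ester
Product: 17 4-methoxybenzyl 4-[(tert-butyldimethylsilyl)oxy]-8a-methyl-6-oxo-1,2,3,4,4a,5,6,8a-octahydronaphthalene-1-carboxylate
Conditions: t-BuMe2SiOSO2CF3, 2,6-lutidine, CH2Cl2, −78 to 0 °C
Reagents that add atoms: tert-butyldimethylsilyl triflate, CC(C)(C)[Si](C)(C)OS(=O)(=O)C(F)(F)F
Why: Silylation of a hindered axial alcohol (syn-axial to C14) needs the silyl triflate; 2,6-lutidine is too weak a base to enolise the enone. The ether shields O1 from the strong base and hydride of the next steps and prevents hemiketal formation with C8.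

Step 11
Reactants: 17 silyl ether enone
Product: 19 4-methoxybenzyl 4-[(tert-butyldimethylsilyl)oxy]-8a-methyl-6-oxo-1,2,3,4,6,8a-hexahydronaphthalene-1-carboxylate (cross-conjugated C6=C7/C9=C10 dienone), via silyl dienol ether 18 (not isolated)
Conditions: Me3SiCl (3 equiv), LiN(i-Pr)2 (1.2 equiv), THF, −78 °C (in situ quench); then Pd(OAc)2 (1.1 equiv), MeCN, rt
Reagents that add atoms: none
Why: Kinetic deprotonation at C9, the only enolisable position of the enone (the γ carbon C5 is quaternary), gives the cross-conjugated silyl dienol ether; Saegusa–Ito oxidation (palladation at C9, β-hydride elimination of C10–H) gives the dienone. The C10 stereocentre disappears here, which is why the trans ring fusion from step 7 is of no consequence.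

Step 12
Reactants: 19 cross-conjugated dienone
Product: 21 4-methoxybenzyl 7-allyl-4-[(tert-butyldimethylsilyl)oxy]-8a-methyl-6-oxo-1,2,3,4,6,7,8,8a-octahydronaphthalene-1-carboxylate (naphthalene numbering; allyl group on eremophilane C7, trans to C14), via lithium enolate 20 (not isolated)
Conditions: Li[HB(s-Bu)3] (1.05 equiv), THF, −78 °C; then allyl bromide (3 equiv), DMPU, −78 to −20 °C
Reagents that add atoms: allyl bromide, C=CCBr
Why: Reductive alkylation of an enone: the bulky hydride adds to C6, the β-carbon of the disubstituted enone, and not to the fully substituted C10, as in the selective saturation of the 1,2-double bond of steroidal 1,4-dien-3-ones. The C7 enolate formed regiospecifically is allylated anti to the axial C14 methyl group (1,3 to C7), which puts the allyl group equatorial and trans to C14; this is also the equilibrium configuration.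

Step 13
Reactants: 21 7-allyl enone
Product: 22 4-methoxybenzyl 4-[(tert-butyldimethylsilyl)oxy]-8a-methyl-6-oxo-7-(2-oxoethyl)-1,2,3,4,6,7,8,8a-octahydronaphthalene-1-carboxylate
Conditions: OsO4 (2 mol%), NaIO4 (4 equiv), 2,6-lutidine, dioxane/H2O, rt
Reagents that add atoms: osmium tetroxide, O=[Os](=O)(=O)=O (regenerated by sodium periodate, [Na+].[O-]I(=O)(=O)=O)
Why: Lemieux–Johnson cleavage: OsO4 dihydroxylates the monosubstituted terminal alkene much faster than the hindered, electron-poor C9=C10 enone, and NaIO4 cleaves the diol and reoxidises osmium. C13 is thus revealed at the aldehyde level while no other reactive alkene is present.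

Step 14
Reactants: 22 silyl ether keto aldehyde
Product: 23 4-methoxybenzyl 4-hydroxy-8a-methyl-6-oxo-7-(2-oxoethyl)-1,2,3,4,6,7,8,8a-octahydronaphthalene-1-carboxylate
Conditions: HF·pyridine, THF/pyridine, 0 °C to rt
Reagents that add atoms: none
Why: Fluoride-mediated Si–O cleavage under buffered, weakly acidic conditions, which spare the aldehyde, the enone and the 4-methoxybenzyl ester. C7 can only equilibrate to the equatorial configuration it already has.

Step 15
Reactants: 24 (S)-4-benzyloxazolidin-2-one; 25 hexanoyl chloride
Product: 26 (S)-4-benzyl-3-hexanoyloxazolidin-2-one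
Conditions: Et3N, DMAP (cat.), CH2Cl2, 0 °C to rt
Reagents that add atoms: none
Why: N-Acylation of the oxazolidinone by the acid chloride under nucleophilic catalysis.

Step 16
Reactants: 26 (S)-4-benzyl-3-hexanoyloxazolidin-2-one
Product: 28 (S)-4-benzyl-3-[(S)-2-methylhexanoyl]oxazolidin-2-one, via sodium enolate 27 (not isolated)
Conditions: NaN(SiMe3)2, THF, −78 °C; MeI, −78 to −40 °C
Reagents that add atoms: iodomethane, CI
Why: Evans alkylation: the chelated Z enolate is methylated on the face opposite the benzyl group, which gives the S configuration at the carbon that becomes C4′ of the side chain.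

Step 17
Reactants: 28 (S)-4-benzyl-3-[(S)-2-methylhexanoyl]oxazolidin-2-one
Product: 29 (S)-2-methylhexan-1-ol
Conditions: LiBH4, MeOH (1 equiv), Et2O, 0 °C
Reagents that add atoms: none
Why: Reductive removal of the auxiliary; hydride attacks the exocyclic imide carbonyl, the α-stereocentre is not enolised, and the oxazolidinone is recovered.

Step 18
Reactants: 29 (S)-2-methylhexan-1-ol; 30 ethyl 2-(triphenylphosphoranylidene)propanoate
Product: 32 ethyl (2E,4S)-2,4-dimethyloct-2-enoate, via (S)-2-methylhexanal 31 (not isolated)
Conditions: TEMPO (10 mol%), PhI(OAc)2, CH2Cl2, rt; then 30, rt to 40 °C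
Reagents that add atoms: none
Why: Oxoammonium oxidation of the primary alcohol stops at the aldehyde; the ylide is added to the same flask so that the configurationally labile α-branched aldehyde is consumed at once. The Wittig reaction of the ester-stabilised α-methyl ylide gives the E trisubstituted enoate.

Step 19
Reactants: 32 ethyl (2E,4S)-2,4-dimethyloct-2-enoate
Product: 33 (2E,4S)-2,4-dimethyloct-2-enoic acid
Conditions: LiOH, THF/MeOH/H2O, 50 °C; then 1 M HCl
Reagents that add atoms: lithium hydroxide, [Li+].[OH-]
Why: Saponification of the ethyl ester; the γ-stereocentre is not deprotonated by hydroxide and the E geometry is retained.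

Step 20
Reactants: 23 core alcohol; 33 (2E,4S)-2,4-dimethyloct-2-enoic acid
Product: 35 4-methoxybenzyl 4-{[(2E,4S)-2,4-dimethyloct-2-enoyl]oxy}-8a-methyl-6-oxo-7-(2-oxoethyl)-1,2,3,4,6,7,8,8a-octahydronaphthalene-1-carboxylate, via acid chloride 34 (not isolated)
Conditions: 33, (COCl)2, DMF (cat.), CH2Cl2, 0 °C to rt, evaporate; then 23, pyridine, DMAP (0.2 equiv), CH2Cl2, 0 °C to rt
Reagents that add atoms: none
Why: Esterification through the acid chloride with nucleophilic catalysis; pyridine is the base so that the enoyl chloride is not converted into a vinylketene, which would scramble the alkene geometry and the γ-stereocentre. The acyl–oxygen bond is formed, so C1 keeps its configuration; the aldehyde is not affected.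

Step 21
Reactants: 35 acylated keto aldehyde
Product: 36 4-methoxybenzyl ester of integric acid, 4-methoxybenzyl 4-{[(2E,4S)-2,4-dimethyloct-2-enoyl]oxy}-8a-methyl-6-oxo-7-(3-oxoprop-1-en-2-yl)-1,2,3,4,6,7,8,8a-octahydronaphthalene-1-carboxylate
Conditions: 37% aq. CH2O, pyrrolidine (10 mol%), EtCO2H (10 mol%), i-PrOH, 45 °C
Reagents that add atoms: formaldehyde, C=O
Why: Amine-catalysed α-methylenation of an aldehyde: enamine Mannich addition to the iminium ion of formaldehyde, then β-elimination of the amine. Only the aldehyde forms an enamine; the C8 ketone with its tertiary α-carbon does not. C7 keeps the equatorial configuration, which is the thermodynamic one.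

Step 22
Reactants: 36 4-methoxybenzyl ester of integric acid
Product: 37 integric acid
Conditions: CF3CO2H/CH2Cl2 (1:10), anisole (5 equiv), 0 °C
Reagents that add atoms: none
Why: Acidolysis of the 4-methoxybenzyl ester through the stabilised benzylic cation, which anisole traps by Friedel–Crafts alkylation. The C1 enoate, the enone and the α-methylene aldehyde tolerate brief dilute acid at 0 °C, and no base touches C7–H.

## Compound list

1 | ethyl 2-(2-methyl-1,3-dioxolan-2-yl)acetate | CCOC(=O)CC1(C)OCCO1 | starting material
2 | 2-(2-methyl-1,3-dioxolan-2-yl)acetaldehyde | O=CCC1(C)OCCO1 | intermediate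
3 | 2-(triphenylphosphoranylidene)propanal | CC(C=O)=P(c1ccccc1)(c1ccccc1)c1ccccc1 | starting material
4 | (E)-2-methyl-4-(2-methyl-1,3-dioxolan-2-yl)but-2-enal | O=C/C(C)=C/CC1(C)OCCO1 | intermediate
5 | 3-bromo-2H-pyran-2-one | O=C1OC=CC=C1Br | starting material
6 | racemic 4-bromo-5-methyl-6-[(2-methyl-1,3-dioxolan-2-yl)methyl]-3-oxo-2-oxabicyclo[2.2.2]oct-7-ene-5-carbaldehyde (formyl syn to the alkene bridge) | O=C[C@@]1(C)[C@H](CC2(C)OCCO2)[C@@H]3OC(=O)[C@@]1(Br)C=C3 | intermediate
7 | racemic 5-methyl-6-[(2-methyl-1,3-dioxolan-2-yl)methyl]-3-oxo-2-oxabicyclo[2.2.2]oct-7-ene-5-carbaldehyde | O=C[C@@]1(C)[C@H](CC2(C)OCCO2)[C@@H]3OC(=O)[C@H]1C=C3 | intermediate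
8 | racemic 5-methyl-6-[(2-methyl-1,3-dioxolan-2-yl)methyl]-3-oxo-2-oxabicyclo[2.2.2]octane-5-carbaldehyde | O=C[C@@]1(C)[C@H](CC2(C)OCCO2)[C@@H]3OC(=O)[C@H]1CC3 | intermediate
9 | racemic 5-methyl-3-oxo-6-(2-oxopropyl)-2-oxabicyclo[2.2.2]octane-5-carbaldehyde | O=C[C@@]1(C)[C@H](CC(C)=O)[C@@H]2OC(=O)[C@H]1CC2 | intermediate
10 | racemic 2-formyl-4-hydroxy-2-methyl-3-(2-oxopropyl)cyclohexane-1-carboxylic acid (potassium salt in the flask) | O=C[C@@]1(C)[C@H](CC(C)=O)[C@H](O)CC[C@@H]1C(=O)O | intermediate
11 | racemic 4,8-dihydroxy-8a-methyl-6-oxodecahydronaphthalene-1-carboxylic acid (trans-fused; both C8 epimers; potassium salt in the flask) | O=C1CC(O)[C@@]2(C)[C@H](C1)[C@H](O)CC[C@@H]2C(=O)O | intermediate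
12 | racemic 4-hydroxy-8a-methyl-6-oxo-1,2,3,4,4a,5,6,8a-octahydronaphthalene-1-carboxylic acid (trans-fused) | O=C1C=C[C@@]2(C)[C@H](C1)[C@H](O)CC[C@@H]2C(=O)O | intermediate
13 | 1-phenylethylamine, single enantiomer (the SMILES of 13 and 14 omit the stereocentre of the amine) | CC(N)c1ccccc1 | starting material
14 | 1-phenylethylammonium salt of the acid enantiomer drawn | O=C1C=C[C@@]2(C)[C@H](C1)[C@H](O)CC[C@@H]2C(=O)[O-].CC([NH3+])c1ccccc1 | intermediate
15 | 4-hydroxy-8a-methyl-6-oxo-1,2,3,4,4a,5,6,8a-octahydronaphthalene-1-carboxylic acid, single enantiomer (same constitution as 12) | O=C1C=C[C@@]2(C)[C@H](C1)[C@H](O)CC[C@@H]2C(=O)O | intermediate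
16 | 4-methoxybenzyl 4-hydroxy-8a-methyl-6-oxo-1,2,3,4,4a,5,6,8a-octahydronaphthalene-1-carboxylate | O=C1C=C[C@@]2(C)[C@H](C1)[C@H](O)CC[C@@H]2C(=O)OCc1ccc(OC)cc1 | intermediate
17 | 4-methoxybenzyl 4-[(tert-butyldimethylsilyl)oxy]-8a-methyl-6-oxo-1,2,3,4,4a,5,6,8a-octahydronaphthalene-1-carboxylate | O=C1C=C[C@@]2(C)[C@H](C1)[C@H](O[Si](C)(C)C(C)(C)C)CC[C@@H]2C(=O)OCc1ccc(OC)cc1 | intermediate
18 | 4-methoxybenzyl 4-[(tert-butyldimethylsilyl)oxy]-8a-methyl-6-[(trimethylsilyl)oxy]-1,2,3,4,4a,8a-hexahydronaphthalene-1-carboxylate | C[Si](C)(C)OC1=C[C@@H]2[C@H](O[Si](C)(C)C(C)(C)C)CC[C@H](C(=O)OCc3ccc(OC)cc3)[C@@]2(C)C=C1 | intermediate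
19 | 4-methoxybenzyl 4-[(tert-butyldimethylsilyl)oxy]-8a-methyl-6-oxo-1,2,3,4,6,8a-hexahydronaphthalene-1-carboxylate | O=C1C=C[C@@]2(C)C(=C1)[C@H](O[Si](C)(C)C(C)(C)C)CC[C@@H]2C(=O)OCc1ccc(OC)cc1 | intermediate
20 | lithium C7–C8 enolate formed from 19 by hydride addition at C6 | [Li+].[O-]C1=CC[C@@]2(C)C(=C1)[C@H](O[Si](C)(C)C(C)(C)C)CC[C@@H]2C(=O)OCc1ccc(OC)cc1 | intermediate
21 | 4-methoxybenzyl 7-allyl-4-[(tert-butyldimethylsilyl)oxy]-8a-methyl-6-oxo-1,2,3,4,6,7,8,8a-octahydronaphthalene-1-carboxylate | C=CC[C@@H]1C[C@@]2(C)C(=CC1=O)[C@H](O[Si](C)(C)C(C)(C)C)CC[C@@H]2C(=O)OCc1ccc(OC)cc1 | intermediate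
22 | 4-methoxybenzyl 4-[(tert-butyldimethylsilyl)oxy]-8a-methyl-6-oxo-7-(2-oxoethyl)-1,2,3,4,6,7,8,8a-octahydronaphthalene-1-carboxylate | O=CC[C@@H]1C[C@@]2(C)C(=CC1=O)[C@H](O[Si](C)(C)C(C)(C)C)CC[C@@H]2C(=O)OCc1ccc(OC)cc1 | intermediate
23 | 4-methoxybenzyl 4-hydroxy-8a-methyl-6-oxo-7-(2-oxoethyl)-1,2,3,4,6,7,8,8a-octahydronaphthalene-1-carboxylate | O=CC[C@@H]1C[C@@]2(C)C(=CC1=O)[C@H](O)CC[C@@H]2C(=O)OCc1ccc(OC)cc1 | intermediate
24 | (S)-4-benzyloxazolidin-2-one | O=C1OC[C@H](Cc2ccccc2)N1 | starting material
25 | hexanoyl chloride | CCCCCC(=O)Cl | starting material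
26 | (S)-4-benzyl-3-hexanoyloxazolidin-2-one | CCCCCC(=O)N1[C@@H](Cc2ccccc2)COC1=O | intermediate
27 | sodium (Z)-enolate of 26 | CCCC/C=C(\[O-])N1[C@@H](Cc2ccccc2)COC1=O.[Na+] | intermediate
28 | (S)-4-benzyl-3-[(S)-2-methylhexanoyl]oxazolidin-2-one | CCCC[C@H](C)C(=O)N1[C@@H](Cc2ccccc2)COC1=O | intermediate
29 | (S)-2-methylhexan-1-ol | CCCC[C@H](C)CO | intermediate
30 | ethyl 2-(triphenylphosphoranylidene)propanoate | CCOC(=O)C(C)=P(c1ccccc1)(c1ccccc1)c1ccccc1 | starting material
31 | (S)-2-methylhexanal | CCCC[C@H](C)C=O | intermediate
32 | ethyl (2E,4S)-2,4-dimethyloct-2-enoate | CCCC[C@H](C)/C=C(\C)C(=O)OCC | intermediate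
33 | (2E,4S)-2,4-dimethyloct-2-enoic acid | CCCC[C@H](C)/C=C(\C)C(=O)O | intermediate
34 | (2E,4S)-2,4-dimethyloct-2-enoyl chloride | CCCC[C@H](C)/C=C(\C)C(=O)Cl | intermediate
35 | 4-methoxybenzyl 4-{[(2E,4S)-2,4-dimethyloct-2-enoyl]oxy}-8a-methyl-6-oxo-7-(2-oxoethyl)-1,2,3,4,6,7,8,8a-octahydronaphthalene-1-carboxylate | O=CC[C@@H]1C[C@@]2(C)C(=CC1=O)[C@H](OC(=O)/C(C)=C/[C@@H](C)CCCC)CC[C@@H]2C(=O)OCc1ccc(OC)cc1 | intermediate
36 | 4-methoxybenzyl ester of integric acid | C=C(C=O)[C@@H]1C[C@@]2(C)C(=CC1=O)[C@H](OC(=O)/C(C)=C/[C@@H](C)CCCC)CC[C@@H]2C(=O)OCc1ccc(OC)cc1 | intermediate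
37 | integric acid | C=C(C=O)[C@@H]1C[C@@]2(C)C(=CC1=O)[C@H](OC(=O)/C(C)=C/[C@@H](C)CCCC)CC[C@@H]2C(=O)O | target

## Step count and least certain steps

Total step count: 22. Longest linear sequence: 17 (steps 1–14 and 20–22); the side-chain branch (steps 15–19) has 5 steps.

**Step 3 (key step).** The cycloaddition may be too slow, because the C4–C5 bond joins two fully substituted carbons; the enal could then polymerise or the adduct lose CO2 when forced. The preference for the formyl-endo, C5-to-C3 orientation may also erode with an α-methyl, β-alkyl enal. Fallback: from 4, use 3,5-dibromo-2H-pyran-2-one (O=C1OC=C(Br)C=C1Br), a more reactive and more endo-selective diene of the same kind, under the same pressure. This gives the racemic dibromo lactone F1. Excess Bu3SnH with AIBN in toluene at 100 °C removes both the bridgehead and the vinyl bromine, and the route is rejoined at 7.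

**Step 4.** The bridgehead radical may add to the neighbouring formyl group, with 1,2-formyl migration, or the stannyl radical may add to the aldehyde oxygen, if hydrogen transfer is not fast enough. Fallback: from 6, mask the aldehyde first with 1,2-bis(trimethylsilyloxy)ethane and catalytic Me3SiOSO2CF3 in CH2Cl2 at −78 °C, giving the bromo lactone bis-dioxolane F2. Bu3SnH/AIBN then gives the debrominated bis-dioxolane F3, and hydrogenation over Rh/Al2O3 the saturated bis-dioxolane F4. The hydrolysis conditions of step 6 remove both dioxolanes and return the route at 9.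

**Step 8.** Crystallisation may not discriminate (mixed crystals, oiling out), or the free amine may add slowly to the enone during heating. Fallback: from 12, esterify the racemate as in step 9 to the racemic 4-methoxybenzyl ester F5. Separate the enantiomers by preparative chromatography on amylose tris(3,5-dimethylphenylcarbamate); the aryl ester gives the phase a handle. The route is rejoined at 16.

**Step 12.** Competing 1,2-reduction of the dienone carbonyl, or proton exchange between the enolate and the product, would give double allylation and loss of material. Fallback: from 19, hydrogenate the disubstituted C6=C7 bond selectively with H2 and (Ph3P)3RhCl in benzene, giving the 9-en-8-one F6. Kinetic deprotonation at C7 with LiN(i-Pr)2 in THF at −78 °C and allyl bromide then return the route at 21.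

**Step 21.** The amine catalyst may add to the new acrolein, or the C11=C12 alkene may migrate into conjugation with C8 through the C7 dienol during prolonged warming. Fallback: from 35, use stoichiometric Me2N=CH2+ I− with i-Pr2NEt in CH2Cl2 at rt to give the Mannich base F7. Quaternise with MeI to the trimethylammonium iodide F8, and eliminate with aqueous NaHCO3/CH2Cl2 at 0 °C; this Hofmann-type elimination uses no secondary amine and no heat. The route is rejoined at 36.

## Further compounds

F1 | step 3 | racemic 4,7-dibromo-5-methyl-6-[(2-methyl-1,3-dioxolan-2-yl)methyl]-3-oxo-2-oxabicyclo[2.2.2]oct-7-ene-5-carbaldehyde | O=C[C@@]1(C)[C@H](CC2(C)OCCO2)[C@@H]3OC(=O)[C@@]1(Br)C=C3Br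
F2 | step 4 | racemic 4-bromo-5-(1,3-dioxolan-2-yl)-5-methyl-6-[(2-methyl-1,3-dioxolan-2-yl)methyl]-2-oxabicyclo[2.2.2]oct-7-en-3-one | O1CCOC1[C@@]2(C)[C@H](CC3(C)OCCO3)[C@@H]4OC(=O)[C@@]2(Br)C=C4
F3 | step 4 | racemic 5-(1,3-dioxolan-2-yl)-5-methyl-6-[(2-methyl-1,3-dioxolan-2-yl)methyl]-2-oxabicyclo[2.2.2]oct-7-en-3-one | O1CCOC1[C@@]2(C)[C@H](CC3(C)OCCO3)[C@@H]4OC(=O)[C@H]2C=C4
F4 | step 4 | racemic 5-(1,3-dioxolan-2-yl)-5-methyl-6-[(2-methyl-1,3-dioxolan-2-yl)methyl]-2-oxabicyclo[2.2.2]octan-3-one | O1CCOC1[C@@]2(C)[C@H](CC3(C)OCCO3)[C@@H]4OC(=O)[C@H]2CC4
F5 | step 8 | racemic 4-methoxybenzyl 4-hydroxy-8a-methyl-6-oxo-1,2,3,4,4a,5,6,8a-octahydronaphthalene-1-carboxylate (racemate of 16) | O=C1C=C[C@@]2(C)[C@H](C1)[C@H](O)CC[C@@H]2C(=O)OCc1ccc(OC)cc1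
F6 | step 12 | 4-methoxybenzyl 4-[(tert-butyldimethylsilyl)oxy]-8a-methyl-6-oxo-1,2,3,4,6,7,8,8a-octahydronaphthalene-1-carboxylate | O=C1CC[C@@]2(C)C(=C1)[C@H](O[Si](C)(C)C(C)(C)C)CC[C@@H]2C(=O)OCc1ccc(OC)cc1
F7 | step 21 | 4-methoxybenzyl 7-[3-(dimethylamino)-1-oxopropan-2-yl]-4-{[(2E,4S)-2,4-dimethyloct-2-enoyl]oxy}-8a-methyl-6-oxo-1,2,3,4,6,7,8,8a-octahydronaphthalene-1-carboxylate (both epimers at the new carbon) | CN(C)CC(C=O)[C@@H]1C[C@@]2(C)C(=CC1=O)[C@H](OC(=O)/C(C)=C/[C@@H](C)CCCC)CC[C@@H]2C(=O)OCc1ccc(OC)cc1
F8 | step 21 | trimethylammonium iodide formed from F7 with iodomethane | C[N+](C)(C)CC(C=O)[C@@H]1C[C@@]2(C)C(=CC1=O)[C@H](OC(=O)/C(C)=C/[C@@H](C)CCCC)CC[C@@H]2C(=O)OCc1ccc(OC)cc1.[I-]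
A1 | alternative 1 | cis-fused methyl 4-(benzyloxy)-8a-methyl-6-oxo-3,4,4a,5,6,7,8,8a-octahydronaphthalene-1-carboxylate (keto enoate from the oxy-Cope shift) | C1C[C@@]2(C)[C@@H](CC1=O)[C@H](OCc3ccccc3)CC=C2C(=O)OC
A2 | alternative 2 | ring-contracted 9(10)-ene acid with C8 as dioxolane and a silyl ether on C1, epimeric at C4 | C1C[C@@]2(C)C(=CC13OCCO3)[C@H](O[Si](C)(C)C(C)(C)C)CC[C@H]2C(=O)O
A3 | alternative 3 | cis-fused bicyclic enone diketone with an exocyclic methylene on C4 | C1=C[C@@]2(C)[C@@H](CC1=O)C(=O)CCC2=C
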